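The slowness of the alpha run after its early minutes was what I had to judge: between 43 min and 49 min the target rose by 0.00540 M. I had to decide whether the eta flask, charged like alpha, was worth leaving until 98 min, or whether its charge should be changed instead.

| flask | substrate | catalyst | time |
|---|---|---|---|
| alpha | 0.600 M | 0.0600 M |  |
| zeta | 0.360 M | 0.0600 M |  |
| beta | 0.900 M | 0.0600 M |  |
| delta | 0.600 M | 0.0300 M |  |
| eta | 0.600 M | 0.0600 M | 98 min |

| run | time / min | [target] / M |
|---|---|---|
| alpha run | 6.1 | 0.1237 |
| alpha run | 12 | 0.1774 |
| alpha run | 18 | 0.2076 |
| alpha run | 24 | 0.2221 |
| alpha run | 31 | 0.2323 |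
| alpha run | 37 | 0.2406 |
| alpha run | 43 | 0.2462 |
| alpha run | 49 | 0.2516 |
| zeta run | 6.1 | 0.0828 |
| zeta run | 12 | 0.1255 |
| zeta run | 18 | 0.1477 |
| zeta run | 24 | 0.1604 |
| zeta run | 31 | 0.1734 |
| zeta run | 37 | 0.1819 |
| zeta run | 43 | 0.1807 |
| zeta run | 49 | 0.1897 |
| beta run | 6.1 | 0.1648 |
| beta run | 12 | 0.2229 |
| beta run | 18 | 0.2569 |
| beta run | 24 | 0.2741 |
| beta run | 31 | 0.2880 |
| beta run | 37 | 0.2972 |
| beta run | 43 | 0.3044 |
| beta run | 49 | 0.3083 |
| delta run | 6.1 | 0.0837 |
| delta run | 12 | 0.1226 |
| delta run | 18 | 0.1498 |
| delta run | 24 | 0.1644 |
| delta run | 31 | 0.1785 |
| delta run | 37 | 0.1834 |
| delta run | 43 | 0.1859 |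
| delta run | 49 | 0.1948 |

(readings scatter by 0.002 M)

- Overall: substrate -> target, with catalyst as catalyst.
- Constant volume, constant temperature.
- The analysis sees a species whether free or bound.
- An order is taken over about fifteen percent of the charge, up and down.

1. order of the initial rate in [substrate], near the charge of the alpha run, the rate being that where two percent of its substrate are target (one fixed amount of target, the same in the runs compared)
2. order of the initial rate in [catalyst], near the charge of the alpha run, the rate being that where two percent of its substrate are target
3. target in the eta run at 98 min, as a share of the substrate charged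

At the last reading the target stood at 52.7% of the charge in the zeta run, 41.9% in the alpha run and 34.3% in the beta run. The share was higher in zeta than in beta, so a richer charge gave a poorer share. I took this to mean a second way out for substrate, first order for the target and second order for the loss.

Dividing one rate by the other removes time. If x is the rate of loss over the rate to target at the charge, then at a fraction f of the charge left:

rate of loss / rate to target = x·f

final share = ln(1 + x) / x

The zeta share, taken as final, gave x = 2.21. With catalyst unchanged, x grows in step with the substrate charged. So the eta flask carries x = 3.69, its loss ratio, the substrate lost over the substrate turned to target at the charge; this is the inverse of a selectivity factor. My final share for eta was 41.9%. The same rule gave 33.9% for the beta run, against its reading of 34.3%. I expected little from the extra time, since my final share for eta stood level with the 41.9% that the alpha run had read at its last reading. The leaner zeta run had read a higher share, 52.7%, than my final share for eta, so my reckoning favoured changing the charge over waiting; I kept the eta flask at its stated charge as the test of the rule.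

The forecast gave 0.85 for the order in substrate, 0.85 for the order in catalyst and 46% for the eta share, saying “That looks like time-dependent catalyst loss”. There we differed: I held to a loss of substrate, and my share was lower than the forecast's.

The flask gave orders of 0.99 and 0.63, and an eta share of 42.7%.

    catalyst + substrate ⇌ catalyst-substrate complex (3.906 M⁻¹ min⁻¹, 0.4998 min⁻¹)
    catalyst-substrate complex → target + catalyst (16.68 min⁻¹)
    2 substrate → homo dimer (0.1782 M⁻¹ min⁻¹)
    2 catalyst ⇌ resting dimer, settled at all times (84.90 M⁻¹)

The shortfall in eta is due to the homo dimer: the simulated eta run without that step reaches 99.7%, against 42.7% as it is. A second simulated eta run removes the pairing of catalyst to resting dimer. Counting that pairing by itself, 26.8% of the catalyst is free at the charge, and the target rate follows free catalyst. Without the pairing, the loss ratio therefore shrinks to 0.989, and the share rule gives 69.5%, against the simulated 69.1%.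

The runs were generated by integration for an exercise, and the scatter is random.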